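**Plan**
- Retrosynthesis: cut the C4–O ether bond on the side of the 5-hydroxy unit (o-quinone methide + alcohol). Trace both flavan units to one (2S)-5,6,7-trimethoxyflavan-4-ol (C4 inversion for the trimethoxy unit; reoxidation, 5-O-demethylation and reduction for the phenolic unit). Then cut the pyran O1–C2 bond (oxa-Michael) and the C2–C3 bond (aldol) back to an acetophenone and benzaldehyde.
- Forward: chalcone, then the pyran ring closed and C4 reduced in one pot, then two branches from the same flavanol, and the two units joined last through oxygen.
- Enabling features: the β-aryloxy ketone O1–C2–C3–C4(=O) of the pyranone ring makes the O1–C2 closure reversible. The peri pair 5-OH/C4–OH on the benzo ring of the phenolic unit is the only site that can give an o-quinone methide without acid.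
- Stereochemistry: C2 of both units comes from one catalytic event (step 2). C4 of the trimethoxy unit comes from inversion of the catalyst-set cis carbinol. C4 of the phenolic unit comes from substrate-controlled pseudo-axial attack trans to the 2-phenyl group.

Key step: step 2

Assumptions: acetophenone 1 is taken as a catalogue compound, and the (S,S)-TsDPEN ruthenium catalyst is taken to deliver the (4S)-carbinol as it does with simple aryl alkyl ketones (the mirror-image catalyst is used if the sense proves opposite).

**Step 1**
Reactants: 1 1-(2-hydroxy-4,5,6-trimethoxyphenyl)ethan-1-one; 2 benzaldehyde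
Product: 3 (E)-1-(2-hydroxy-4,5,6-trimethoxyphenyl)-3-phenylprop-2-en-1-one
Conditions: KOH (aq.), EtOH, rt
Reagents that add atoms: none
Why: Claisen–Schmidt aldol condensation of the methyl ketone enolate with non-enolizable benzaldehyde, followed by E1cB dehydration, should give the (E)-enone; any flavanone formed by premature cyclization is harmless because it enters step 2 as well.

**Step 2**
Reactants: 3 (E)-1-(2-hydroxy-4,5,6-trimethoxyphenyl)-3-phenylprop-2-en-1-one
Product: 5 (2S,4S)-5,6,7-trimethoxy-2-phenylchroman-4-ol, via racemic flavanone 4 (not isolated)
Conditions: DBU (5 equiv), MeCN, 40 °C; then RuCl[(S,S)-TsDPEN](p-cymene) (2 mol %), HCO2H (3 equiv), 40 °C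
Reagents that add atoms: none
Why: Proposed new method: DBU deprotonates the 2'-phenol of 3 and the phenoxide closes the pyranone ring by 6-endo-trig oxa-Michael addition to the enone β-carbon (the O1–C2 bond) to give racemic 4, whose β-aryloxy ketone keeps re-opening by E1cB retro-oxa-Michael in the basic formate medium, so that the two C2 enantiomers interconvert through 3. The ruthenium hydride of the (S,S)-TsDPEN complex reduces C4=O by outer-sphere hydride/proton transfer to the (4S)-carbinol, and only in (2S)-4 does this catalyst-preferred face coincide with the pseudo-axial trajectory that the half-chair pyranone itself favors (the one that gives the cis alcohol with borohydride), so (2S)-4 should be drained selectively. The closest known reaction types are the dynamic kinetic resolution by asymmetric transfer hydrogenation of 2-substituted chroman-4-ones that racemize by retro-oxa-Michael/oxa-Michael, and the kinetic resolution of flavanones by transfer hydrogenation; new here is entry from the open chalcone and reliance on this racemization for a 2-aryl-5-alkoxy case. C2 is thus set by catalyst selection between equilibrating enantiomers (Curtin–Hammett), and C4 by the catalyst, reinforced by the cis preference of the substrate. The step needs reduction of the closed ketone to outrun both reduction of the open enone and reduction of (2R)-4: the 6'-methoxy group twists the aryl ketone of 3 out of conjugation and pushes the equilibrium to the closed form, the open form is present as an electron-rich phenoxide that is a poor hydride acceptor, and the excess of DBU over HCO2H keeps ring opening fast.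

**Step 3**
Reactants: 5 (2S,4S)-5,6,7-trimethoxy-2-phenylchroman-4-ol
Product: 6 (2S,4R)-5,6,7-trimethoxy-2-phenylchroman-4-yl 4-nitrobenzoate
Conditions: 4-nitrobenzoic acid, PPh3, DIAD, toluene/THF, −20 °C to rt
Reagents that add atoms: 4-nitrobenzoic acid, O=C(O)c1ccc(cc1)[N+](=O)[O-]
Why: Mitsunobu esterification, in which the C4 alkoxyphosphonium is displaced by carboxylate with inversion (4S to 4R); any ionization to the stabilized benzylic cation should be captured along the same pseudo-axial path, so both pathways converge on the 2,4-trans ester.

**Step 4**
Reactants: 6 (2S,4R)-5,6,7-trimethoxy-2-phenylchroman-4-yl 4-nitrobenzoate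
Product: 7 (2S,4R)-5,6,7-trimethoxy-2-phenylchroman-4-ol
Conditions: LiOH, THF/H2O, 0 °C to rt
Reagents that add atoms: none
Why: Saponification by acyl–oxygen cleavage leaves the C4–O bond and hence the (4R) configuration untouched; aqueous rather than methanolic base avoids solvolysis to a 4-methyl ether.

**Step 5**
Reactants: 5 (2S,4S)-5,6,7-trimethoxy-2-phenylchroman-4-ol
Product: 8 (2S)-5,6,7-trimethoxy-2-phenylchroman-4-one
Conditions: Dess–Martin periodinane, NaHCO3, CH2Cl2, 0 °C to rt
Reagents that add atoms: none
Why: Dess–Martin oxidation of the secondary benzylic alcohol restores the C4 carbonyl needed to direct the demethylation of step 6; the buffered, non-basic medium should not open the pyranone, so C2 is retained.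

**Step 6**
Reactants: 8 (2S)-5,6,7-trimethoxy-2-phenylchroman-4-one
Product: 9 (2S)-5-hydroxy-6,7-dimethoxy-2-phenylchroman-4-one
Conditions: BCl3 (1.2 equiv), CH2Cl2, −78 to 0 °C; then H2O
Reagents that add atoms: none
Why: Chelation-controlled Lewis acid ether cleavage: BCl3 bridges C4=O and the peri 5-methoxy oxygen in a six-membered chelate and chloride removes only that methyl group, while the low temperature and near-stoichiometric reagent should spare the 6- and 7-methoxy groups and the C2 center.

**Step 7**
Reactants: 9 (2S)-5-hydroxy-6,7-dimethoxy-2-phenylchroman-4-one
Product: 10 (2S,4S)-6,7-dimethoxy-2-phenylchromane-4,5-diol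
Conditions: NaBH4, THF/EtOH, 0 °C; pH 7 buffer work-up, used at once
Reagents that add atoms: none
Why: Borohydride reduction with pseudo-axial hydride delivery should give mainly the 2,4-cis diol; the C4 configuration is of no consequence because it is erased in step 8.

**Step 8**
Reactants: 10 (2S,4S)-6,7-dimethoxy-2-phenylchromane-4,5-diol; 7 (2S,4R)-5,6,7-trimethoxy-2-phenylchroman-4-ol
Product: 12 beilschmieflavonoid B, via o-quinone methide 11 (not isolated)
Conditions: 7 (2 equiv), 4 Å molecular sieves, toluene, 70 °C; excess 7 recovered
Reagents that add atoms: none
Why: Thermal dehydration of the o-hydroxybenzyl alcohol gives o-quinone methide 11 (only this partner is activated in the absence of acid), and oxa-Michael addition of alcohol 7 to C4 along the pseudo-axial trajectory anti to the equatorial 2-phenyl group should set (4R) in the phenolic unit with rearomatization, while the carbinol center of 7 is retained because its C–O bond is not broken.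

**Compound list**
1 | 1-(2-hydroxy-4,5,6-trimethoxyphenyl)ethan-1-one (2'-hydroxy-4',5',6'-trimethoxyacetophenone) | CC(=O)c1c(O)cc(OC)c(OC)c1OC | starting material
2 | benzaldehyde | O=Cc1ccccc1 | starting material
3 | (E)-1-(2-hydroxy-4,5,6-trimethoxyphenyl)-3-phenylprop-2-en-1-one | COc1cc(O)c(C(=O)/C=C/c2ccccc2)c(OC)c1OC | intermediate
4 | racemic 5,6,7-trimethoxy-2-phenylchroman-4-one (racemic flavanone) | O=C1CC(c2ccccc2)Oc2cc(OC)c(OC)c(OC)c21 | intermediate
5 | (2S,4S)-5,6,7-trimethoxy-2-phenylchroman-4-ol (2,4-cis) | O[C@H]1C[C@@H](c2ccccc2)Oc2cc(OC)c(OC)c(OC)c21 | intermediate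
6 | (2S,4R)-5,6,7-trimethoxy-2-phenylchroman-4-yl 4-nitrobenzoate (2,4-trans) | O=C(O[C@@H]1C[C@@H](c2ccccc2)Oc2cc(OC)c(OC)c(OC)c21)c1ccc(cc1)[N+](=O)[O-] | intermediate
7 | (2S,4R)-5,6,7-trimethoxy-2-phenylchroman-4-ol (2,4-trans) | O[C@@H]1C[C@@H](c2ccccc2)Oc2cc(OC)c(OC)c(OC)c21 | intermediate
8 | (2S)-5,6,7-trimethoxy-2-phenylchroman-4-one | O=C1C[C@@H](c2ccccc2)Oc2cc(OC)c(OC)c(OC)c21 | intermediate
9 | (2S)-5-hydroxy-6,7-dimethoxy-2-phenylchroman-4-one | O=C1C[C@@H](c2ccccc2)Oc2cc(OC)c(OC)c(O)c21 | intermediate
10 | (2S,4S)-6,7-dimethoxy-2-phenylchromane-4,5-diol (2,4-cis) | O[C@H]1C[C@@H](c2ccccc2)Oc2cc(OC)c(OC)c(O)c21 | intermediate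
11 | (2S)-6,7-dimethoxy-2-phenyl-2,3-dihydro-5H-chromen-5-one (o-quinone methide, C4=C4a) | COC1=C(OC)C(=O)C2=CC[C@@H](c3ccccc3)OC2=C1 | intermediate
12 | beilschmieflavonoid B | COc1cc2c(c(O)c1OC)[C@H](O[C@@H]1C[C@@H](c3ccccc3)Oc3cc(OC)c(OC)c(OC)c31)C[C@@H](c1ccccc1)O2 | target

**Step count**
Total: 8 steps. Longest linear sequence: 6 steps (steps 1, 2, 5, 6, 7, 8).

**Steps most likely to fail**

Step 2. Ring opening and reclosure may be slower than reduction of the mismatched enantiomer, which would erode both selectivities, or the open enone may be reduced at the C=C or C=O bond. The fallback separates ring closure from stereoselection and uses known chemistry. It sets out from 3: cyclization with NaOAc in refluxing EtOH should give isolated racemic flavanone 4. Compound 4 is then resolved kinetically by transfer hydrogenation without strong base (RuCl[(S,S)-TsDPEN](p-cymene), HCO2H/Et3N 5:2, EtOAc, rt, run to about half conversion). This should give 5 together with unreacted (2R)-5,6,7-trimethoxy-2-phenylchroman-4-one F1. F1 is separated, racemized back to 4 with DBU in MeCN in a separate flask, and resubmitted. The fallback comes back to the route at 5.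

Step 8. Self-condensation or tautomerization of the o-quinone methide may outrun its capture by the hindered secondary alcohol, and the addition is reversible at the reaction temperature. The fallback replaces thermal dehydration by base-triggered release from a storable precursor. It sets out from 10: sodium 4-methylbenzenesulfinate in HCO2H/H2O at rt should give (2S,4R)-6,7-dimethoxy-4-[(4-methylphenyl)sulfonyl]-2-phenylchroman-5-ol F2 (either C4 epimer serves). F2 is added at 0 °C to the sodium alkoxide of 7 (7, NaH, THF). The phenoxide should expel sulfinate to give 11 in the presence of the alkoxide, whose adduct cannot revert under these conditions. The fallback comes back to the route at 12.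

Step 3. E1 loss of the C3 proton from the ionized alkoxyphosphonium (elimination to the 2H-chromene) may outcompete carboxylate capture. The fallback replaces steps 3 and 4 by an SN1 epimerization with water as the nucleophile and makes no compound outside the list (F0). It sets out from 5: dilute HCl in acetone/H2O at rt ionizes C4 reversibly. Water should return mainly along the pseudo-axial path, and the pseudo-axial trans alcohol also escapes the peri clash with the 5-methoxy group. The mixture is separated, recovered 5 is recycled, and the fallback comes back to the route at 7.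

**Further compounds**
F1 | step 2 | (2R)-5,6,7-trimethoxy-2-phenylchroman-4-one | O=C1C[C@H](c2ccccc2)Oc2cc(OC)c(OC)c(OC)c21
F2 | step 8 | (2S,4R)-6,7-dimethoxy-4-[(4-methylphenyl)sulfonyl]-2-phenylchroman-5-ol | Cc1ccc(cc1)S(=O)(=O)[C@@H]1C[C@@H](c2ccccc2)Oc2cc(OC)c(OC)c(O)c21
F0 | step 3 | none | none
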